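**Assumption:** the target is (S)-14-methylhexadecyl 2,3-dihydroxybenzoate (C24H40O4). 12-Bromododec-1-ene and Pseudomonas fluorescens lipase (Amano lipase AK) are taken as purchased.

## Retrosynthetic overview

1. Ester C–O: target ⇒ (S)-14-methylhexadecan-1-ol + 2,3-bis(benzyloxy)benzoic acid; the benzyl ethers come off last by hydrogenolysis.
2. C1–OH ⇒ terminal alkene (hydroboration–oxidation); C15–C16 (the ethyl branch) ⇒ primary tosylate + Me2CuLi.
3. C12–C13 ⇒ Cu-catalysed sp3–sp3 coupling of a C3 chiral tosylate with dodec-11-enylmagnesium bromide.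
4. Stereocentre ⇒ lipase-catalysed desymmetrisation of achiral 2-methylpropane-1,3-diol. The acetylated arm becomes the long chain and the free-OH arm becomes the ethyl group.
5. Rings: none are formed; the benzene ring is bought intact as 2,3-dihydroxybenzoic acid.

## Forward route

**Step 1**
Reactants: 1, 2-methylpropane-1,3-diol
Product: 2, (S)-3-hydroxy-2-methylpropyl acetate
Conditions: Pseudomonas fluorescens lipase (Amano AK), vinyl acetate (3 equiv), CHCl3, 25–30 °C, run on until ca. 40% diacetate (GC); filter, concentrate cold, quick chromatography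
Reagents that add atoms: vinyl acetate, C=COC(C)=O
Why: Lipase-catalysed enantiotopic-group-selective transesterification (desymmetrisation of a prochiral diol). The enzyme acetylates the pro-S hydroxymethyl group and so creates the stereocentre catalytically. Continuing to partial diacetate formation removes the minor (R)-monoacetate as the achiral diacetate, which should bring 2 to ≥98% ee.

**Step 2**
Reactants: 2
Product: 3, (R)-3-[(tert-butyldiphenylsilyl)oxy]-2-methylpropyl acetate
Conditions: TBDPSCl, imidazole, CH2Cl2, 0 °C (2 added at once to the premixed reagents)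
Reagents that add atoms: tert-butyl(chloro)diphenylsilane, CC(C)(C)[Si](Cl)(c1ccccc1)c1ccccc1
Why: Standard silylation of the free primary alcohol. It is done immediately so that 1,3-acyl migration, which would racemise 2, cannot compete; the descriptor changes S → R by CIP priority only.

**Step 3**
Reactants: 3
Product: 4, (R)-3-[(tert-butyldiphenylsilyl)oxy]-2-methylpropan-1-ol
Conditions: K2CO3, MeOH, 0 °C → rt; ee checked on 4 by Mosher ester NMR
Reagents that add atoms: none
Why: Base-catalysed methanolysis (transesterification) removes the acetate; the TBDPS ether is stable and does not migrate under these mild conditions.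

**Step 4**
Reactants: 4
Product: 5, (S)-3-[(tert-butyldiphenylsilyl)oxy]-2-methylpropyl 4-methylbenzenesulfonate
Conditions: TsCl, Et3N, DMAP (cat.), CH2Cl2, 0 °C → rt
Reagents that add atoms: p-toluenesulfonyl chloride, Cc1ccc(cc1)S(Cl)(=O)=O
Why: Routine sulfonylation of a primary alcohol; no bond to the stereocentre is made or broken (R → S is a priority change only).

**Step 5**
Reactants: 6, 12-bromododec-1-ene
Product: 7, dodec-11-en-1-ylmagnesium bromide
Conditions: Mg turnings (I2-activated), THF, slow addition, 25–40 °C; titrated before use
Reagents that add atoms: magnesium, [Mg]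
Why: Grignard formation from an unhindered primary bromide; slow addition limits Wurtz coupling and the remote alkene is inert.

**Step 6**
Reactants: 5; 7 (2.5 equiv)
Product: 8, (R)-tert-butyl[(2-methylpentadec-14-en-1-yl)oxy]diphenylsilane
Conditions: Li2CuCl4 (5 mol %), THF, −78 °C → rt
Reagents that add atoms: none beyond reactant 7
Why: Kochi-type Cu-catalysed cross-coupling of a primary tosylate with a primary alkyl Grignard. Displacement is at CH2, so the adjacent stereocentre is untouched, and the silyl ether tolerates the conditions.

**Step 7**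
Reactants: 8
Product: 9, (R)-2-methylpentadec-14-en-1-ol
Conditions: TBAF, THF, rt
Reagents that add atoms: none
Why: Fluoride-mediated desilylation; the alkene and the stereocentre are unaffected.

**Step 8**
Reactants: 9
Product: 10, (R)-2-methylpentadec-14-en-1-yl 4-methylbenzenesulfonate
Conditions: TsCl, Et3N, DMAP (cat.), CH2Cl2, 0 °C → rt
Reagents that add atoms: p-toluenesulfonyl chloride, Cc1ccc(cc1)S(Cl)(=O)=O
Why: Routine sulfonylation of the primary alcohol, activating the second arm for methylation.

**Step 9**
Reactants: 10
Product: 11, (S)-14-methylhexadec-1-ene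
Conditions: Me2CuLi (5 equiv, from MeLi/CuI), Et2O, −30 → 0 °C
Reagents that add atoms: lithium dimethylcuprate, [Li+].C[Cu-]C
Why: SN2 displacement of a primary tosylate by a Gilman cuprate turns CH2OTs into CH2CH3. The geometry at the stereocentre is unchanged; the descriptor becomes S only because the new ethyl group ranks below the long chain.

**Step 10**
Reactants: 11
Product: 12, (S)-14-methylhexadecan-1-ol
Conditions: 9-BBN, THF, 0 °C → rt; then 3 M NaOH, 30% H2O2, 0 °C → rt
Reagents that add atoms: hydrogen peroxide, OO (9-BBN delivers only H)
Why: Anti-Markovnikov hydroboration–oxidation of the terminal alkene gives the primary alcohol with >99:1 regioselectivity; the remote stereocentre is not involved.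

**Step 11**
Reactants: 13, 2,3-dihydroxybenzoic acid
Product: 14, benzyl 2,3-bis(benzyloxy)benzoate
Conditions: BnBr (3.5 equiv), K2CO3, DMF, 60 °C
Reagents that add atoms: benzyl bromide, BrCc1ccccc1
Why: Exhaustive Williamson O-alkylation of both phenols and the carboxylate, masking the catechol before coupling.

**Step 12**
Reactants: 14
Product: 15, 2,3-bis(benzyloxy)benzoic acid
Conditions: 2 M NaOH (aq), MeOH/THF, 60 °C; then 1 M HCl
Reagents that add atoms: sodium hydroxide, [Na+].[OH-]
Why: Saponification cleaves only the benzyl ester; the aryl benzyl ethers are stable to base.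

**Step 13**
Reactants: 12; 15
Product: 16, (S)-14-methylhexadecyl 2,3-bis(benzyloxy)benzoate
Conditions: EDC·HCl, DMAP, CH2Cl2, 0 °C → rt
Reagents that add atoms: none
Why: Steglich esterification of an unhindered primary alcohol with the protected acid; protecting the catechol prevents self-acylation.

**Step 14**
Reactants: 16
Product: 17, Gentiside C, (S)-14-methylhexadecyl 2,3-dihydroxybenzoate
Conditions: H2 (1 atm), 10% Pd/C, EtOAc, rt; filter under N2
Reagents that add atoms: none
Why: Hydrogenolysis cleaves the two benzylic C–O bonds; the alkyl ester is not benzylic and the saturated stereocentre is unaffected.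

## Compound list

1 | 2-methylpropane-1,3-diol | CC(CO)CO | starting material
2 | (S)-3-hydroxy-2-methylpropyl acetate | OC[C@H](C)COC(C)=O | intermediate
3 | (R)-3-[(tert-butyldiphenylsilyl)oxy]-2-methylpropyl acetate | CC(C)(C)[Si](c1ccccc1)(c1ccccc1)OC[C@H](C)COC(C)=O | intermediate
4 | (R)-3-[(tert-butyldiphenylsilyl)oxy]-2-methylpropan-1-ol | CC(C)(C)[Si](c1ccccc1)(c1ccccc1)OC[C@H](C)CO | intermediate
5 | (S)-3-[(tert-butyldiphenylsilyl)oxy]-2-methylpropyl 4-methylbenzenesulfonate | CC(C)(C)[Si](c1ccccc1)(c1ccccc1)OC[C@H](C)COS(=O)(=O)c1ccc(C)cc1 | intermediate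
6 | 12-bromododec-1-ene | C=CCCCCCCCCCCBr | starting material
7 | dodec-11-en-1-ylmagnesium bromide | C=CCCCCCCCCCC[Mg]Br | intermediate
8 | (R)-tert-butyl[(2-methylpentadec-14-en-1-yl)oxy]diphenylsilane | CC(C)(C)[Si](c1ccccc1)(c1ccccc1)OC[C@H](C)CCCCCCCCCCCC=C | intermediate
9 | (R)-2-methylpentadec-14-en-1-ol | OC[C@H](C)CCCCCCCCCCCC=C | intermediate
10 | (R)-2-methylpentadec-14-en-1-yl 4-methylbenzenesulfonate | Cc1ccc(cc1)S(=O)(=O)OC[C@H](C)CCCCCCCCCCCC=C | intermediate
11 | (S)-14-methylhexadec-1-ene | CC[C@H](C)CCCCCCCCCCCC=C | intermediate
12 | (S)-14-methylhexadecan-1-ol | CC[C@H](C)CCCCCCCCCCCCCO | intermediate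
13 | 2,3-dihydroxybenzoic acid | OC(=O)c1cccc(O)c1O | starting material
14 | benzyl 2,3-bis(benzyloxy)benzoate | O=C(OCc1ccccc1)c1cccc(OCc2ccccc2)c1OCc1ccccc1 | intermediate
15 | 2,3-bis(benzyloxy)benzoic acid | OC(=O)c1cccc(OCc2ccccc2)c1OCc1ccccc1 | intermediate
16 | (S)-14-methylhexadecyl 2,3-bis(benzyloxy)benzoate | CC[C@H](C)CCCCCCCCCCCCCOC(=O)c1cccc(OCc2ccccc2)c1OCc1ccccc1 | intermediate
17 | Gentiside C, (S)-14-methylhexadecyl 2,3-dihydroxybenzoate | CC[C@H](C)CCCCCCCCCCCCCOC(=O)c1cccc(O)c1O | target

## Summary

Total step count: 14.
Longest linear sequence: 11 steps (1–4, 6–10, 13, 14). Step 5 is a 1-step side branch and steps 11–12 a 2-step side branch.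

Steps most likely to fail, with fallbacks:

1. **Step 1 (lipase desymmetrisation).** The ee depends on how far the reaction is run, and monoacetate 2 can racemise by 1,3-acyl migration during isolation. Fallback: set the centre by Rh–bisphosphine-catalysed asymmetric hydrogenation of methyl 2-(hydroxymethyl)acrylate to (S)-methyl 3-hydroxy-2-methylpropanoate. TBDPS protection and DIBAL-H reduction then rejoin the route at 4.
2. **Step 6 (Cu-catalysed coupling at the β-branched tosylate).** Displacement may be slow, with Grignard homocoupling or elimination competing. Fallback: convert 5 into the phenyl sulfone (PhSNa, then oxidation), lithiate it and alkylate with bromide 6, so that the C–C bond forms at the unbranched primary bromide. Reductive desulfonylation (Mg/MeOH) then gives 8.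
3. **Step 9 (cuprate methylation of the β-branched tosylate).** Displacement may be slow, with competing elimination or reduction. Fallback: oxidise 9 to the α-methyl aldehyde (buffered Dess–Martin, used cold and at once) and add MeMgBr. The resulting secondary hydroxyl is then removed by Barton–McCombie deoxygenation (xanthate, Bu3SnH/AIBN) to give 11.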